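**Retrosynthetic overview**

1. Target ⇐ its tris-benzyl ether by hydrogenolysis. Ring C is the only ring that is built, and it is closed last, from a 1,2-diaryl-3,3-dimethoxypropan-1-one whose single free phenol sits beside the future 8-OMe.
2. That acetal ⇐ a 2'-hydroxychalcone by oxidative 1,2-aryl shift with Tl(NO3)3. The chalcone ⇐ crossed aldol (Claisen–Schmidt) condensation of a ring A acetophenone with a ring B benzaldehyde; this C–C bond joins the two halves.
3. Ring A ketone ⇐ symmetric 2-methoxyresorcinol: bis-MOM ether, Ir C–H borylation/oxidation para to OMe, benzylation, ortho-lithiation/acetylation, MOM removal, benzylation of the non-chelated OH.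
4. Ring B aldehyde ⇐ 5-bromovanillin: Cu-mediated hydroxylation, selective 4-O-methylation, benzylation.
5. Ring order: rings A and B are bought as benzenes and decorated; ring C (the pyranone) is formed in the penultimate step.

Assumption: the target has no stereocentre, so it is a single achiral compound and no step needs stereocontrol.

**Route**

Step 1
Reactants: 1 2-methoxybenzene-1,3-diol (2-methoxyresorcinol)
Product: 2 2-methoxy-1,3-bis(methoxymethoxy)benzene
Conditions: NaH, MOMCl, DMF, 0 °C to rt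
Reagents that add atoms: chloromethyl methyl ether (MOMCl), COCCl
Why: Williamson-type O-alkylation of both phenoxides gives the bis-MOM acetal, which is inert to base and to the iridium catalyst and later directs lithiation.

Step 2
Reactants: 2 2-methoxy-1,3-bis(methoxymethoxy)benzene
Product: 3 2-[4-methoxy-3,5-bis(methoxymethoxy)phenyl]-4,4,5,5-tetramethyl-1,3,2-dioxaborolane
Conditions: B2pin2 (1.0 equiv), [Ir(OMe)(cod)]2 (1.5 mol %), 4,4'-di-tert-butyl-2,2'-bipyridine (3 mol %), THF, 80 °C (sealed tube)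
Reagents that add atoms: bis(pinacolato)diboron, CC1(C)OB(OC1(C)C)B1OC(C)(C)C(C)(C)O1
Why: Iridium-catalysed aromatic C–H borylation is governed by sterics, and C5–H is the only ring hydrogen without an ortho substituent, so boron enters para to the methoxy group only.

Step 3
Reactants: 3 2-[4-methoxy-3,5-bis(methoxymethoxy)phenyl]-4,4,5,5-tetramethyl-1,3,2-dioxaborolane
Product: 4 4-methoxy-3,5-bis(methoxymethoxy)phenol
Conditions: H2O2 (30% aq.), NaOH (aq.), THF, 0 °C to rt
Reagents that add atoms: hydrogen peroxide, OO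
Why: Alkaline peroxide oxidation of the arylboronate (1,2-aryl shift from boron to oxygen, then hydrolysis) puts OH exactly where boron was and leaves the MOM acetals alone.

Step 4
Reactants: 4 4-methoxy-3,5-bis(methoxymethoxy)phenol
Product: 5 5-(benzyloxy)-2-methoxy-1,3-bis(methoxymethoxy)benzene
Conditions: BnBr, K2CO3, DMF, rt
Reagents that add atoms: benzyl bromide, BrCc1ccccc1
Why: Williamson ether synthesis on the only free phenol installs the benzyl group that becomes the 5-O-benzyl of the isoflavone.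

Step 5
Reactants: 5 5-(benzyloxy)-2-methoxy-1,3-bis(methoxymethoxy)benzene
Product: 8 1-[6-(benzyloxy)-3-methoxy-2,4-bis(methoxymethoxy)phenyl]ethan-1-one, via aryllithium 6 (not isolated), via tetrahedral lithium adduct 7 (not isolated)
Conditions: n-BuLi (1.1 equiv), THF, −78 to 0 °C; then MeC(O)N(OMe)Me, −78 °C to rt; then H2O
Reagents that add atoms: N-methoxy-N-methylacetamide, CC(=O)N(C)OC (the acetyl group); n-butyllithium, [Li]CCCC (the lithium of 6 and 7 only)
Why: In this directed ortho-metalation the two remaining ring hydrogens are equivalent by symmetry and each lies between an OMOM and an OBn group, and the Weinreb amide gives a chelated tetrahedral adduct that releases the methyl ketone only on quench, so there is one regioisomer and no over-addition.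

Step 6
Reactants: 8 1-[6-(benzyloxy)-3-methoxy-2,4-bis(methoxymethoxy)phenyl]ethan-1-one
Product: 9 1-[6-(benzyloxy)-2,4-dihydroxy-3-methoxyphenyl]ethan-1-one
Conditions: HCl (3 M aq.), MeOH, 50 °C
Reagents that add atoms: none
Why: Acid-catalysed methanolysis of the two MOM acetals (transacetalisation to dimethoxymethane) does not touch benzyl or methyl ethers, and the ketone-deactivated ring resists alkylation by the formaldehyde equivalent.

Step 7
Reactants: 9 1-[6-(benzyloxy)-2,4-dihydroxy-3-methoxyphenyl]ethan-1-one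
Product: 10 1-[4,6-bis(benzyloxy)-2-hydroxy-3-methoxyphenyl]ethan-1-one
Conditions: BnBr (1.05 equiv), K2CO3, acetone, reflux
Reagents that add atoms: benzyl bromide, BrCc1ccccc1
Why: In this chelation-controlled Williamson benzylation the 2-OH is locked in a hydrogen bond to the ketone while the 4-OH, para to the acetyl group, is free and more acidic, so only O4 is alkylated and the phenol beside the methoxy group stays free.

Step 8
Reactants: 11 3-bromo-4-hydroxy-5-methoxybenzaldehyde (5-bromovanillin)
Product: 12 3,4-dihydroxy-5-methoxybenzaldehyde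
Conditions: NaOH (aq.), Cu powder (cat.), reflux under N2; then HCl to pH 2
Reagents that add atoms: sodium hydroxide, [Na+].[OH-]
Why: Copper-mediated (Ullmann-type) hydroxylation of the aryl bromide in hot aqueous alkali replaces Br by OH, and the aldehyde is shielded from Cannizzaro reaction because it is conjugated to the para phenoxide.

Step 9
Reactants: 12 3,4-dihydroxy-5-methoxybenzaldehyde
Product: 13 3-hydroxy-4,5-dimethoxybenzaldehyde
Conditions: Me2SO4 (1.05 equiv), Na2CO3, acetone, reflux
Reagents that add atoms: dimethyl sulfate, COS(=O)(=O)OC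
Why: In this selective Williamson methylation the 4-OH para to the aldehyde is the most acidic phenol and the one deprotonated by the weak base, so one equivalent of Me2SO4 methylates it and leaves the 3-OH.

Step 10
Reactants: 13 3-hydroxy-4,5-dimethoxybenzaldehyde
Product: 14 3-(benzyloxy)-4,5-dimethoxybenzaldehyde
Conditions: BnBr, K2CO3, DMF, rt
Reagents that add atoms: benzyl bromide, BrCc1ccccc1
Why: Williamson ether synthesis masks the ring B phenol with the same group used on ring A, so one hydrogenolysis frees all three phenols at the end.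

Step 11
Reactants: 10 1-[4,6-bis(benzyloxy)-2-hydroxy-3-methoxyphenyl]ethan-1-one; 14 3-(benzyloxy)-4,5-dimethoxybenzaldehyde
Product: 16 (E)-1-[4,6-bis(benzyloxy)-2-hydroxy-3-methoxyphenyl]-3-[3-(benzyloxy)-4,5-dimethoxyphenyl]prop-2-en-1-one, via aldol adduct 15 (not isolated)
Conditions: KOH (50% aq.), EtOH/THF, rt, 48 h; then cold dil. HCl
Reagents that add atoms: none
Why: In this Claisen–Schmidt (crossed aldol) condensation only ketone 10 can form an enolate and only aldehyde 14, which has no α-hydrogen, can accept it, and E1cB loss of water from the aldol gives the conjugated E-enone.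

Step 12
Reactants: 16 (E)-1-[4,6-bis(benzyloxy)-2-hydroxy-3-methoxyphenyl]-3-[3-(benzyloxy)-4,5-dimethoxyphenyl]prop-2-en-1-one
Product: 17 1-[4,6-bis(benzyloxy)-2-hydroxy-3-methoxyphenyl]-2-[3-(benzyloxy)-4,5-dimethoxyphenyl]-3,3-dimethoxypropan-1-one (racemic)
Conditions: Tl(NO3)3·3H2O (1.2 equiv), MeOH/CH2Cl2, rt
Reagents that add atoms: methanol, CO
Why: In this oxidative chalcone rearrangement, oxythallation of the enone by trivalent thallium in methanol is followed by a 1,2-shift of the electron-rich ring B aryl group and capture by methanol, which places ring B on the α-carbon and leaves the former β-carbon as a dimethyl acetal; the new stereocentre is racemic and is lost in the next step.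

Step 13
Reactants: 17 1-[4,6-bis(benzyloxy)-2-hydroxy-3-methoxyphenyl]-2-[3-(benzyloxy)-4,5-dimethoxyphenyl]-3,3-dimethoxypropan-1-one
Product: 19 5,7-bis(benzyloxy)-3-[3-(benzyloxy)-4,5-dimethoxyphenyl]-8-methoxy-4H-chromen-4-one, via 2-methoxyisoflavanone 18 (not isolated)
Conditions: HCl (10% aq.), MeOH/THF, reflux
Reagents that add atoms: none
Why: In this acid-catalysed cyclisation–elimination the only free phenol, the one beside the methoxy group, attacks the oxocarbenium ion from the acetal and loss of the second methanol gives the pyranone ring C, which fixes the methoxy group at C8.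

Step 14
Reactants: 19 5,7-bis(benzyloxy)-3-[3-(benzyloxy)-4,5-dimethoxyphenyl]-8-methoxy-4H-chromen-4-one
Product: 20 5,7-dihydroxy-3-(3-hydroxy-4,5-dimethoxyphenyl)-8-methoxy-4H-chromen-4-one (isoirigenin)
Conditions: H2 (1 atm), 10% Pd/C, THF/MeOH, rt
Reagents that add atoms: none
Why: Catalytic hydrogenolysis cleaves the three benzyl ethers under neutral conditions, which leaves the methyl ethers untouched and avoids acid-induced ring opening and reclosure (Wessely–Moser isomerisation) to the 6-methoxy isomer.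

**Compound list**

1 | 2-methoxybenzene-1,3-diol (2-methoxyresorcinol) | COc1c(O)cccc1O | starting material
2 | 2-methoxy-1,3-bis(methoxymethoxy)benzene | COCOc1cccc(OCOC)c1OC | intermediate
3 | 2-[4-methoxy-3,5-bis(methoxymethoxy)phenyl]-4,4,5,5-tetramethyl-1,3,2-dioxaborolane | COCOc1cc(B2OC(C)(C)C(C)(C)O2)cc(OCOC)c1OC | intermediate
4 | 4-methoxy-3,5-bis(methoxymethoxy)phenol | COCOc1cc(O)cc(OCOC)c1OC | intermediate
5 | 5-(benzyloxy)-2-methoxy-1,3-bis(methoxymethoxy)benzene | COCOc1cc(OCc2ccccc2)cc(OCOC)c1OC | intermediate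
6 | [6-(benzyloxy)-3-methoxy-2,4-bis(methoxymethoxy)phenyl]lithium (not isolated) | [Li]c1c(OCOC)c(OC)c(OCOC)cc1OCc1ccccc1 | intermediate
7 | lithium 1-[6-(benzyloxy)-3-methoxy-2,4-bis(methoxymethoxy)phenyl]-1-[methoxy(methyl)amino]ethan-1-olate (racemic, not isolated) | [Li]OC(C)(N(C)OC)c1c(OCOC)c(OC)c(OCOC)cc1OCc1ccccc1 | intermediate
8 | 1-[6-(benzyloxy)-3-methoxy-2,4-bis(methoxymethoxy)phenyl]ethan-1-one | CC(=O)c1c(OCOC)c(OC)c(OCOC)cc1OCc1ccccc1 | intermediate
9 | 1-[6-(benzyloxy)-2,4-dihydroxy-3-methoxyphenyl]ethan-1-one | CC(=O)c1c(O)c(OC)c(O)cc1OCc1ccccc1 | intermediate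
10 | 1-[4,6-bis(benzyloxy)-2-hydroxy-3-methoxyphenyl]ethan-1-one | CC(=O)c1c(O)c(OC)c(OCc2ccccc2)cc1OCc1ccccc1 | intermediate
11 | 3-bromo-4-hydroxy-5-methoxybenzaldehyde (5-bromovanillin) | COc1cc(C=O)cc(Br)c1O | starting material
12 | 3,4-dihydroxy-5-methoxybenzaldehyde | COc1cc(C=O)cc(O)c1O | intermediate
13 | 3-hydroxy-4,5-dimethoxybenzaldehyde | COc1cc(C=O)cc(O)c1OC | intermediate
14 | 3-(benzyloxy)-4,5-dimethoxybenzaldehyde | COc1cc(C=O)cc(OCc2ccccc2)c1OC | intermediate
15 | 1-[4,6-bis(benzyloxy)-2-hydroxy-3-methoxyphenyl]-3-[3-(benzyloxy)-4,5-dimethoxyphenyl]-3-hydroxypropan-1-one (racemic aldol adduct, not isolated) | COc1cc(C(O)CC(=O)c2c(O)c(OC)c(OCc3ccccc3)cc2OCc2ccccc2)cc(OCc2ccccc2)c1OC | intermediate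
16 | (E)-1-[4,6-bis(benzyloxy)-2-hydroxy-3-methoxyphenyl]-3-[3-(benzyloxy)-4,5-dimethoxyphenyl]prop-2-en-1-one | COc1cc(/C=C/C(=O)c2c(O)c(OC)c(OCc3ccccc3)cc2OCc2ccccc2)cc(OCc2ccccc2)c1OC | intermediate
17 | 1-[4,6-bis(benzyloxy)-2-hydroxy-3-methoxyphenyl]-2-[3-(benzyloxy)-4,5-dimethoxyphenyl]-3,3-dimethoxypropan-1-one (racemic) | COC(OC)C(C(=O)c1c(O)c(OC)c(OCc2ccccc2)cc1OCc1ccccc1)c1cc(OC)c(OC)c(OCc2ccccc2)c1 | intermediate
18 | 5,7-bis(benzyloxy)-3-[3-(benzyloxy)-4,5-dimethoxyphenyl]-2,8-dimethoxy-2,3-dihydro-4H-chromen-4-one (racemic mixture of diastereomers, not isolated) | COC1Oc2c(OC)c(OCc3ccccc3)cc(OCc3ccccc3)c2C(=O)C1c1cc(OC)c(OC)c(OCc2ccccc2)c1 | intermediate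
19 | 5,7-bis(benzyloxy)-3-[3-(benzyloxy)-4,5-dimethoxyphenyl]-8-methoxy-4H-chromen-4-one | COc1cc(-c2coc3c(OC)c(OCc4ccccc4)cc(OCc4ccccc4)c3c2=O)cc(OCc2ccccc2)c1OC | intermediate
20 | 5,7-dihydroxy-3-(3-hydroxy-4,5-dimethoxyphenyl)-8-methoxy-4H-chromen-4-one (isoirigenin, achiral) | COc1cc(-c2coc3c(OC)c(O)cc(O)c3c2=O)cc(O)c1OC | target

**Step count and risks**

Total step count: 14. Longest linear sequence: 11 steps (steps 1–7, then 11–14, from 1 to 20). The ring B branch (steps 8–10) joins at step 11.

Risk 1, step 5. The danger is metalation of the benzylic CH2 of the OBn group or enolisation of the amide by the hindered aryllithium. The fallback sets out from 5 and reverses the order of events. Both MOM ethers are cleaved first (HCl, MeOH, 40 °C) to give 5-(benzyloxy)-2-methoxybenzene-1,3-diol F1. This symmetric resorcinol is then acylated by a Hoesch reaction (MeCN, ZnCl2, HCl gas, Et2O, 0 °C), and the precipitated 1-[6-(benzyloxy)-2,4-dihydroxy-3-methoxyphenyl]ethan-1-iminium chloride F2 is hydrolysed in hot water to 9, where the route is rejoined. C4 and C6 of the resorcinol are equivalent, so the regiochemistry stays unambiguous.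

Risk 2, step 9. The danger is methylation at O3 or at both phenols. The fallback sets out from 11 and brings in the oxygen only after both methyl groups are in place. The single phenol of 11 is methylated (MeI, K2CO3, DMF) to 3-bromo-4,5-dimethoxybenzaldehyde F3. The C–Br bond is converted to C–B by Miyaura borylation (B2pin2, PdCl2(dppf), KOAc, dioxane, 85 °C) to give 3,4-dimethoxy-5-(4,4,5,5-tetramethyl-1,3,2-dioxaborolan-2-yl)benzaldehyde F4. The boronate is oxidised (NaBO3·4H2O, THF/H2O, rt) to 13, where the route is rejoined; step 8 is bypassed as well.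

Risk 3, step 12. The danger is aurone formation or oxidation of the ring A phenol by trivalent thallium. The fallback sets out from 16 and replaces the aryl shift by an aroyl shift. The 2'-OH is capped (NaH, MOMCl, DMF) to give (E)-1-[4,6-bis(benzyloxy)-3-methoxy-2-(methoxymethoxy)phenyl]-3-[3-(benzyloxy)-4,5-dimethoxyphenyl]prop-2-en-1-one F5. Weitz–Scheffer epoxidation (H2O2, NaOH, MeOH/THF) gives racemic [4,6-bis(benzyloxy)-3-methoxy-2-(methoxymethoxy)phenyl]{trans-3-[3-(benzyloxy)-4,5-dimethoxyphenyl]oxiran-2-yl}methanone F6. BF3·OEt2 (CH2Cl2, −20 °C) opens the epoxide at the benzylic carbon and induces a 1,2-aroyl shift to racemic 3-[4,6-bis(benzyloxy)-3-methoxy-2-(methoxymethoxy)phenyl]-2-[3-(benzyloxy)-4,5-dimethoxyphenyl]-3-oxopropanal F7. HCl in MeOH then removes the MOM group and cyclodehydrates to 19, where the route is rejoined; 17, 18 and step 13 are bypassed.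

**Further compounds**

F1 | step 5 | 5-(benzyloxy)-2-methoxybenzene-1,3-diol | COc1c(O)cc(OCc2ccccc2)cc1O
F2 | step 5 | 1-[6-(benzyloxy)-2,4-dihydroxy-3-methoxyphenyl]ethan-1-iminium chloride | CC(=[NH2+])c1c(O)c(OC)c(O)cc1OCc1ccccc1.[Cl-]
F3 | step 9 | 3-bromo-4,5-dimethoxybenzaldehyde | COc1cc(C=O)cc(Br)c1OC
F4 | step 9 | 3,4-dimethoxy-5-(4,4,5,5-tetramethyl-1,3,2-dioxaborolan-2-yl)benzaldehyde | COc1cc(C=O)cc(B2OC(C)(C)C(C)(C)O2)c1OC
F5 | step 12 | (E)-1-[4,6-bis(benzyloxy)-3-methoxy-2-(methoxymethoxy)phenyl]-3-[3-(benzyloxy)-4,5-dimethoxyphenyl]prop-2-en-1-one | COCOc1c(OC)c(OCc2ccccc2)cc(OCc2ccccc2)c1C(=O)/C=C/c1cc(OC)c(OC)c(OCc2ccccc2)c1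
F6 | step 12 | [4,6-bis(benzyloxy)-3-methoxy-2-(methoxymethoxy)phenyl]{trans-3-[3-(benzyloxy)-4,5-dimethoxyphenyl]oxiran-2-yl}methanone (racemic; one enantiomer drawn) | COCOc1c(OC)c(OCc2ccccc2)cc(OCc2ccccc2)c1C(=O)[C@@H]1O[C@H]1c1cc(OC)c(OC)c(OCc2ccccc2)c1
F7 | step 12 | 3-[4,6-bis(benzyloxy)-3-methoxy-2-(methoxymethoxy)phenyl]-2-[3-(benzyloxy)-4,5-dimethoxyphenyl]-3-oxopropanal (racemic) | COCOc1c(OC)c(OCc2ccccc2)cc(OCc2ccccc2)c1C(=O)C(C=O)c1cc(OC)c(OC)c(OCc2ccccc2)c1
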